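## Retrosynthetic overview

1. Target 10 ⇐ reductive C3–O cleavage of the 3β,4β-epoxy ketone 9 ⇐ titanium-directed benzoate opening (C5, inversion) of the trans-diepoxide 8.
2. 8 ⇐ two successive epoxidations of the o-quinol dienone 6 (the biogenetic grandifloracin monomer): first the α-oxirane at C5–C6 (cis to the tertiary OH), then the β-oxirane at C3–C4 (anti to the first).
3. 6 ⇐ oxidation of the secondary carbinol of the diene-diol monobenzoate 5 ⇐ reduction and mono-benzoylation of the benzoate cis-dihydrodiol 2.
4. The carbocycle is not constructed: as in the proposed biogenesis by arene oxidation, it is unveiled from benzoic acid 1 by enzymatic dearomatising ipso,ortho-dihydroxylation, which fixes the C1 configuration. The only rings formed are the two oxiranes, in the biogenetic order.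

Assumption/convention: the whole-cell benzoate dioxygenase catalyst (Ralstonia eutropha B9) counts as a reagent; descriptive locants are C1 = quaternary carbinol carbon, C2 = its neighbour that ends as C=O, then C3–C6 round the ring; β = face of the C1 carbon substituent, α = face of the C1 hydroxyl.

## Route

Step 1
Reactants: 1 benzoic acid
Product: 2 (1S,2R)-1,2-dihydroxycyclohexa-3,5-diene-1-carboxylic acid
Conditions: Ralstonia eutropha B9 whole cells, 1 fed as sodium salt, fructose, mineral medium pH 7.4, air, 30 °C; then pH 3 at 0 °C, EtOAc extraction, crystallisation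
Reagents that add atoms: dioxygen O=O
Why: Benzoate 1,2-dioxygenase (enzymatic dearomatising cis-dihydroxylation by a Rieske non-haem iron enzyme) adds both atoms of O2 to the ipso and ortho carbons from one face, so C1 and C2 are set by the enzyme (cis, >95% ee, raised by crystallisation), and the dehydrogenase-deficient strain lets the diol accumulate.

Step 2
Reactants: 2 (1S,2R)-1,2-dihydroxycyclohexa-3,5-diene-1-carboxylic acid
Product: 3 (1R,2R)-1-(hydroxymethyl)cyclohexa-3,5-diene-1,2-diol
Conditions: LiAlH4 (4 equiv), THF, 0 → 40 °C; Fieser work-up (H2O, 15% NaOH), kept basic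
Reagents that add atoms: none
Why: Lithium aluminium hydride reduction of an α-hydroxy carboxylate to the primary alcohol leaves the unactivated diene and both stereocentres untouched, and the strictly basic work-up avoids acid-triggered dehydrative aromatisation of the diene-diol.

Step 3
Reactants: 3 (1R,2R)-1-(hydroxymethyl)cyclohexa-3,5-diene-1,2-diol; 4 benzoyl chloride
Product: 5 [(1R,6R)-1,6-dihydroxycyclohexa-2,4-dien-1-yl]methyl benzoate
Conditions: BzCl (1.05 equiv), 2,4,6-collidine, CH2Cl2, −40 → −20 °C
Reagents that add atoms: benzoyl chloride (4) O=C(Cl)c1ccccc1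
Why: Kinetically selective O-acylation (benzoylation with a hindered pyridine base) takes the only primary hydroxyl, the tertiary C1-OH being inert and the secondary C2-OH being flanked by the quaternary centre; no stereocentre is touched.

Step 4
Reactants: 5 [(1R,6R)-1,6-dihydroxycyclohexa-2,4-dien-1-yl]methyl benzoate
Product: 7 [(1S,2S,6S)-2-hydroxy-3-oxo-7-oxabicyclo[4.1.0]hept-4-en-2-yl]methyl benzoate (5α,6α-epoxy enone; oxirane cis to the tertiary OH), via o-quinol dienone 6 (not isolated)
Conditions: DMP (1.3 equiv), NaHCO3, CH2Cl2 (0.01 M), −10 °C, 40 min; then TFDO (2 equiv, in CF3COCH3), −30 °C, 15 min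
Reagents that add atoms: methyl(trifluoromethyl)dioxirane CC1(OO1)C(F)(F)F
Why: Proposed new method: Dess–Martin oxidation of the doubly allylic C2 carbinol gives the o-quinol 6, which in known chemistry dimerises by Diels–Alder reaction, but at 0.01 M and −30 °C this bimolecular dimerisation should be slower than oxygen transfer from the very electrophilic dioxirane to the more electron-rich γ,δ-alkene, delivered to the α face by hydrogen bonding to the C1-OH and by screening of the β face by CH2OBz, so C5 and C6 are set as the oxirane cis to the tertiary hydroxyl (closest known reactions: hydroxyl-directed dioxirane or peracid epoxidation of 2,4-cyclohexadienones at the distal double bond and in situ interception of o-quinols by dienophiles).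

Step 5
Reactants: 7 5α,6α-epoxy enone
Product: 8 3β,4β:5α,6α-diepoxy-1α-hydroxy-1β-(benzoyloxymethyl)cyclohexan-2-one (trans-diepoxide)
Conditions: TBHP (2 equiv, in decane), DBU (0.3 equiv), CH2Cl2, 0 °C
Reagents that add atoms: tert-butyl hydroperoxide CC(C)(C)OO
Why: Weitz–Scheffer nucleophilic epoxidation, in which the tert-butylperoxide anion adds to C4 of the enone anti to the allylic C5–O bond of the α-oxirane and the enolate closes on the peroxide oxygen, gives the β-oxirane (trans-diepoxide, as in crotepoxide-type natural products) while the benzoate and the tertiary carbinol survive the mild base.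

Step 6
Reactants: 8 trans-diepoxide; 1 benzoic acid
Product: 9 5β-benzoyloxy-3β,4β-epoxy-1α,6α-dihydroxy-1β-(benzoyloxymethyl)cyclohexan-2-one
Conditions: PhCO2H (2 equiv), Ti(OiPr)4 (1.5 equiv), CH2Cl2, rt; aqueous work-up
Reagents that add atoms: benzoic acid (1) OC(=O)c1ccccc1
Why: Sharpless-type Ti(OiPr)4-mediated opening of a 2,3-epoxy alcohol, in which the C1 titanium alkoxide on the α face chelates and activates only the syn α-oxirane and benzoate attacks its distal carbon C5 (C6 is neopentylic) from the β face with inversion, sets 5β-OBz and 6α-OH and leaves the unchelated β-oxirane alone.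

Step 7
Reactants: 9 5β-benzoyloxy-3β,4β-epoxy ketone
Product: 10 [(1S,2S,3R,4R)-3-benzoyloxy-1,2,4-trihydroxy-6-oxocyclohexyl]methyl benzoate (target)
Conditions: (PhSe)2 (1.5 equiv), NaBH4 (3 equiv), EtOH, 0 °C; AcOH (3 equiv); then 9, 0 °C → rt
Reagents that add atoms: none
Why: Miyashita organoselenium reduction of an α,β-epoxy ketone, in which benzeneselenolate opens the oxirane at the carbonyl-activated α-carbon C3 and a second selenolate removes the selenium to give the enol that AcOH protonates, cleaves only the C3–O bond, so the 4β-hydroxyl keeps the configuration set in step 5 and the buffered medium prevents E1cB dehydration and 5→4 benzoate migration.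

## Compound list

1 | benzoic acid | OC(=O)c1ccccc1 | starting material
2 | (1S,2R)-1,2-dihydroxycyclohexa-3,5-diene-1-carboxylic acid (cis-diol, both OH α, CO2H β) | OC(=O)[C@@]1(O)[C@H](O)C=CC=C1 | intermediate
3 | (1R,2R)-1-(hydroxymethyl)cyclohexa-3,5-diene-1,2-diol (cis-diol) | OC[C@@]1(O)[C@H](O)C=CC=C1 | intermediate
4 | benzoyl chloride | O=C(Cl)c1ccccc1 | starting material
5 | [(1R,6R)-1,6-dihydroxycyclohexa-2,4-dien-1-yl]methyl benzoate (primary monobenzoate of 3) | O=C(OC[C@@]1(O)[C@H](O)C=CC=C1)c1ccccc1 | intermediate
6 | (R)-(1-hydroxy-6-oxocyclohexa-2,4-dien-1-yl)methyl benzoate (o-quinol dienone; C2 carbinol of 5 oxidised) | O=C(OC[C@@]1(O)C(=O)C=CC=C1)c1ccccc1 | intermediate (not isolated)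
7 | [(1S,2S,6S)-2-hydroxy-3-oxo-7-oxabicyclo[4.1.0]hept-4-en-2-yl]methyl benzoate (5α,6α-epoxide of 6, oxirane cis to C1-OH) | O=C(OC[C@@]1(O)C(=O)C=C[C@@H]2O[C@H]12)c1ccccc1 | intermediate
8 | 3β,4β:5α,6α-diepoxy-1α-hydroxy-1β-(benzoyloxymethyl)cyclohexan-2-one (trans-diepoxide) | O=C(OC[C@@]1(O)C(=O)[C@H]2O[C@H]2[C@@H]3O[C@H]13)c1ccccc1 | intermediate
9 | 5β-benzoyloxy-3β,4β-epoxy-1α,6α-dihydroxy-1β-(benzoyloxymethyl)cyclohexan-2-one | O=C(OC[C@@]1(O)C(=O)[C@H]2O[C@H]2[C@@H](OC(=O)c2ccccc2)[C@@H]1O)c1ccccc1 | intermediate
10 | [(1S,2S,3R,4R)-3-benzoyloxy-1,2,4-trihydroxy-6-oxocyclohexyl]methyl benzoate (1α-OH, 4β-OH, 5β-OBz, 6α-OH) | O=C(OC[C@@]1(O)C(=O)C[C@@H](O)[C@@H](OC(=O)c2ccccc2)[C@@H]1O)c1ccccc1 | target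

## Step count and risks

Total step count: 7. Longest linear sequence: 7 steps (1 → 10; fully linear, with 1 used again as the benzoate source in step 6).

Three steps most likely to fail:

**Step 4.** The Diels–Alder dimerisation of the o-quinol 6 may outrun the epoxidation. The fallback sets out from 5 and comes back to the route at 7. TESCl/imidazole (DMF, 0 °C) silylates only the secondary C2-OH and gives the 2-O-triethylsilyl ether F1. VO(acac)2 (cat.)/TBHP in CH2Cl2, which epoxidises only alkenes allylic to a free hydroxyl, is then steered by the tertiary C1-OH alone to C5=C6 and gives the 5α,6α-epoxy silyl ether F2 at the alcohol oxidation level. TBAF/AcOH (THF, 0 °C) frees the 5α,6α-epoxy-1α,2α-diol F3, and DMP/NaHCO3 oxidation of its allylic C2-OH gives 7. The dimerisation-prone dienone never exists in this sequence.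

**Step 6.** Benzoate may attack C6 or the β-oxirane, or titanium may deliver isopropoxide. The fallback sets out from 7 and comes back at 9. Acid-catalysed hydrolysis of the allylic oxirane of 7 (cat. HClO4, THF/H2O, 0 °C) at the allylic C5 with inversion gives the trans-5β,6α-diol enone F4. Hydroxyl-guided nucleophilic epoxidation (TBHP, Triton B, 0 °C), delivered syn to the allylic C5-OH by hydrogen bonding, gives the 3β,4β-epoxy-1α,5β,6α-triol ketone F5. Selective benzoylation of the less hindered C5-OH (BzCl, collidine, −40 °C; C6-OH sits next to the quaternary centre, C1-OH is tertiary) gives 9.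

**Step 2.** The polyanionic aluminate of the unprotected diol acid may be too insoluble for clean reduction, or the very polar triol may be lost on the aluminium salts. The fallback sets out from 2 and comes back at 3. Esterification with TMSCHN2 (MeOH/toluene, 0 °C) gives the methyl ester F6, a neutral α-hydroxy ester that NaBH4 in EtOH at 0 °C reduces through chelation-activated hydride delivery, with a simple borate work-up, to give 3.

## Further compounds

F1 | step 4 | 2-O-triethylsilyl ether of 5 (1α-OH free, 2α-OTES, CH2OBz β) | O=C(OC[C@@]1(O)[C@H](O[Si](CC)(CC)CC)C=CC=C1)c1ccccc1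
F2 | step 4 | 5α,6α-epoxide of F1 (oxirane cis to C1-OH) | O=C(OC[C@@]1(O)[C@H](O[Si](CC)(CC)CC)C=C[C@@H]2O[C@H]12)c1ccccc1
F3 | step 4 | 5α,6α-epoxy-1α,2α-dihydroxy-1β-(benzoyloxymethyl)cyclohex-3-ene | O=C(OC[C@@]1(O)[C@H](O)C=C[C@@H]2O[C@H]12)c1ccccc1
F4 | step 6 | 1α,5β,6α-trihydroxy-1β-(benzoyloxymethyl)cyclohex-3-en-2-one (trans-5,6-diol enone) | O=C(OC[C@@]1(O)C(=O)C=C[C@@H](O)[C@@H]1O)c1ccccc1
F5 | step 6 | 3β,4β-epoxy-1α,5β,6α-trihydroxy-1β-(benzoyloxymethyl)cyclohexan-2-one | O=C(OC[C@@]1(O)C(=O)[C@H]2O[C@H]2[C@@H](O)[C@@H]1O)c1ccccc1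
F6 | step 2 | methyl (1S,2R)-1,2-dihydroxycyclohexa-3,5-diene-1-carboxylate | COC(=O)[C@@]1(O)[C@H](O)C=CC=C1
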